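**Strategy.** The flavanone is cut at O1–C2 and C3–C4: O1, C8a, C4a and C4 of ring A and the pyranone are an ortho-quinone methide heterodiene, and C2(aryl)–C3 is a 4-silyloxystyrene. A single chiral-acid-catalysed hetero-[4+2] of the 4-methoxy ortho-quinone methide, made in situ from a salicylaldehyde and trimethyl orthoformate, closes the pyran ring, forms both bonds and sets C2; the C4 methoxy group is the latent ketone. The precursor is 2-hydroxy-3-iodo-6-methoxy-4-(triisopropylsilyloxy)benzaldehyde. Its iodine (future C8) is later turned into a formyl group, to which the separately built C2'–C9' chain is added as an alkyltitanium under catalyst control.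

Key step: step 4

Remark: side-chain carbons are numbered C1' (carbinol carbon on C8) to C9' (benzylic CH2 of the terminal aryl group); the target is read as 2S, 1'S, 3'R, 4'E, 7'S.

**Route**

Step 1
Reactants: 1 2,4-dihydroxy-6-methoxybenzaldehyde
Product: 2 2,4-dihydroxy-3-iodo-6-methoxybenzaldehyde
Conditions: I2 (1.0 equiv), NaHCO3, THF/H2O, 0 °C
Reagents that add atoms: iodine, II
Why: Electrophilic aromatic iodination of the phenoxide should go to C3, the position ortho to the chelated 2-hydroxyl and flanked by both hydroxyls, as in the ortho-iodination of 2-hydroxy-4,6-dioxygenated aryl carbonyl compounds that leads to 8-iodoflavonoids; one equivalent of iodine at 0 °C limits di-iodination, and an NOE between H-5 and the methoxyl group is to confirm the site.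

Step 2
Reactants: 2 2,4-dihydroxy-3-iodo-6-methoxybenzaldehyde
Product: 3 2-hydroxy-3-iodo-6-methoxy-4-(triisopropylsilyloxy)benzaldehyde
Conditions: TIPSCl (1.1 equiv), imidazole, DMF, 0 °C to rt
Reagents that add atoms: triisopropylsilyl chloride, CC(C)[Si](Cl)(C(C)C)C(C)C
Why: Imidazole-mediated phenol silylation is selective for the acidic, non-chelated 4-hydroxyl because the 2-hydroxyl is hydrogen-bonded to the aldehyde and flanked by iodine; the bulky triisopropylsilyl group is chosen because this oxygen sits para to the cationic carbon in step 4 and later para and ortho to two carbonyl groups, where a smaller silyl group would be solvolysed.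

Step 3
Reactants: 4 4-acetoxystyrene
Product: 6 4-(tert-butyldimethylsilyloxy)styrene, via 4-vinylphenol 5 (not isolated)
Conditions: K2CO3 (0.2 equiv), MeOH, rt; concentrate; TBSCl, imidazole, CH2Cl2, 0 °C
Reagents that add atoms: tert-butyldimethylsilyl chloride, CC(C)(C)[Si](C)(C)Cl
Why: Base-catalysed methanolysis of the aryl acetate followed by imidazole-mediated silylation of the crude phenol, which is not stored because it polymerises, should give the protected styrene.

Step 4
Reactants: 3 2-hydroxy-3-iodo-6-methoxy-4-(triisopropylsilyloxy)benzaldehyde; 6 4-(tert-butyldimethylsilyloxy)styrene; 7 trimethyl orthoformate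
Product: 10 (2S,4S)-2-[4-(tert-butyldimethylsilyloxy)phenyl]-8-iodo-4,5-dimethoxy-7-(triisopropylsilyloxy)chromane, via dimethyl acetal 8 (not isolated), via ortho-quinone methide 9 (not isolated)
Conditions: 7 (1.5 equiv), BINOL-derived N-triflylphosphoramide bearing 3,3'-bis(2,4,6-triisopropylphenyl) groups (5 mol %, antipode giving 2S), 5 Å MS, toluene, −40 °C, 6 (1.5 equiv) added slowly; Et3N quench
Reagents that add atoms: none
Why: Proposed new method: acid-catalysed acetalisation of 3 by 7 and loss of methanol should give the O-methyl oxocarbenium ion/ortho-quinone methide 9, ion-paired and hydrogen-bonded through its ring oxygen to the chiral phosphoramide anion, and the electron-rich styrene 6 adds in an asynchronous inverse-electron-demand hetero-[4+2], C3–C4 first and then O1–C2. The closest known reaction types are the achiral-acid three-component coupling of salicylaldehydes, orthoformates and styrenes to racemic 2,4-cis 4-alkoxyflavans and chiral Brønsted acid catalysed cycloadditions of other ortho-quinone methides and salicylaldehyde-acetal-derived oxocarbenium ions with enol ethers; the enantioselective variant with a styrene is the unproven element. The pyran ring is closed by the cycloaddition itself, in the stepwise limit by capture of the 4-silyloxybenzyl cation by the phenolic O1 to form the six-membered ring with rearomatisation of ring A. C2 is set by the chiral counter-anion, which shields one face of the bound heterodiene (the catalyst antipode giving 2S is to be found by screening), while C4 follows from endo approach of the aryl group (2,4-cis) and is inconsequential because it becomes the ketone. The step needs regioselectivity, which follows from polarity (styrene CH2 to the cationic C4, oxygen to the benzylic C2), and chemoselectivity over styrene oligomerisation and para-quinone methide formation, which is secured by the silylated para oxygen, the single free ortho hydroxyl, the iodine blocking the future C8 and the slow addition of 6 at low temperature.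

Step 5
Reactants: 10 (2S,4S)-2-[4-(tert-butyldimethylsilyloxy)phenyl]-8-iodo-4,5-dimethoxy-7-(triisopropylsilyloxy)chromane
Product: 11 (2S)-2-[4-(tert-butyldimethylsilyloxy)phenyl]-8-iodo-5-methoxy-7-(triisopropylsilyloxy)chroman-4-one
Conditions: DDQ (1.3 equiv), CH2Cl2/pH 7 buffer, 0 °C to rt
Reagents that add atoms: water, O
Why: DDQ oxidation of an electron-rich benzylic methyl ether: hydride abstraction from C4 (benzylic to the trioxygenated ring A and alpha to the methoxy oxygen, far more hydridic than C2–H) gives an oxocarbenium ion that water converts by way of the hemiketal into the ketone, so that both C4 epimers converge and C2 stays untouched under these non-basic conditions.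

Step 6
Reactants: 11 (2S)-2-[4-(tert-butyldimethylsilyloxy)phenyl]-8-iodo-5-methoxy-7-(triisopropylsilyloxy)chroman-4-one
Product: 12 (2S)-2-[4-(tert-butyldimethylsilyloxy)phenyl]-5-methoxy-4-oxo-7-(triisopropylsilyloxy)chromane-8-carbaldehyde
Conditions: Pd(PPh3)4 (5 mol %), CO (3 bar), Bu3SnH (1.2 equiv, syringe pump), toluene, 50 °C
Reagents that add atoms: carbon monoxide, [C-]#[O+]
Why: Palladium-catalysed reductive carbonylation (formylation) of an aryl iodide: oxidative addition, CO insertion (favoured at a hindered aryl–palladium bond) and hydride transfer from slowly added tin hydride should give the aldehyde under neutral conditions that spare the base-sensitive C2 centre and the aryl silyl ethers.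

Step 7
Reactants: 13 tert-butyl(4-iodophenoxy)dimethylsilane; 14 allyl alcohol
Product: 15 3-[4-(tert-butyldimethylsilyloxy)phenyl]propanal
Conditions: Pd(OAc)2 (2 mol %), Bu4NCl, NaHCO3, DMF, 40 °C
Reagents that add atoms: none
Why: Heck arylation of allyl alcohol under phase-transfer (Jeffery) conditions: β-hydride elimination towards the carbinol carbon gives the enol and hence the 3-arylpropanal directly.

Step 8
Reactants: 15 3-[4-(tert-butyldimethylsilyloxy)phenyl]propanal
Product: 16 (3S)-1-[4-(tert-butyldimethylsilyloxy)phenyl]hex-5-en-3-ol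
Conditions: (R)-BINOL (10 mol %), Ti(OiPr)4 (10 mol %), 4 Å MS, allyltributylstannane (1.2 equiv), CH2Cl2, −20 °C; aq. NaHCO3
Reagents that add atoms: allyltributylstannane, C=CC[Sn](CCCC)(CCCC)CCCC
Why: Keck asymmetric allylation: the (R)-BINOL–titanium Lewis acid directs allyl transfer from tin to the Re face of the aliphatic aldehyde, which sets the future C7' as S.

Step 9
Reactants: 16 (3S)-1-[4-(tert-butyldimethylsilyloxy)phenyl]hex-5-en-3-ol
Product: 17 (3S)-1-[4-(tert-butyldimethylsilyloxy)phenyl]-3-(triethylsilyloxy)hex-5-ene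
Conditions: TESCl (1.2 equiv), imidazole, CH2Cl2, 0 °C
Reagents that add atoms: triethylsilyl chloride, CC[Si](Cl)(CC)CC
Why: Standard silylation of a secondary alcohol; triethylsilyl is chosen so that the final buffered fluoride treatment removes it as easily as the aryl silyl ethers.

Step 10
Reactants: 18 (Z)-but-2-ene-1,4-diol; 19 4-(tert-butyldimethylsilyloxy)phenylboronic acid
Product: 20 (2R)-2-[4-(tert-butyldimethylsilyloxy)phenyl]but-3-en-1-ol
Conditions: 18 (3 equiv), [Rh(OH)(L)]2 (2.5 mol %; L = chiral 2,5-diphenylbicyclo[2.2.2]octa-2,5-diene, antipode giving R), 1,4-dioxane, 30 °C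
Reagents that add atoms: none
Why: Rhodium-catalysed enantioselective substitutive arylation of a cis-allylic diol: enantioface-selective carborhodation of the symmetric alkene, controlled by the chiral diene ligand, followed by β-hydroxide elimination should give the 2-arylbut-3-en-1-ol and regenerate the hydroxorhodium catalyst without added base, which sets the future C3' as R.

Step 11
Reactants: 20 (2R)-2-[4-(tert-butyldimethylsilyloxy)phenyl]but-3-en-1-ol
Product: 21 tert-butyl{4-[(2R)-1-iodobut-3-en-2-yl]phenoxy}dimethylsilane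
Conditions: PPh3, I2, imidazole, CH2Cl2, 0 °C, dark
Reagents that add atoms: iodine, II
Why: Appel iodination (SN2 displacement of the alkoxyphosphonium ion by iodide at the primary carbon) under cold, buffered conditions should leave the adjacent stereocentre and the aryl silyl ether untouched.

Step 12
Reactants: 21 tert-butyl{4-[(2R)-1-iodobut-3-en-2-yl]phenoxy}dimethylsilane; 17 (3S)-1-[4-(tert-butyldimethylsilyloxy)phenyl]-3-(triethylsilyloxy)hex-5-ene
Product: 22 (2R,3E,6S)-1-iodo-2,8-bis[4-(tert-butyldimethylsilyloxy)phenyl]-6-(triethylsilyloxy)oct-3-ene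
Conditions: 17 (2.5 equiv), second-generation Hoveyda–Grubbs catalyst (5 mol %), 1,4-benzoquinone (10 mol %), CH2Cl2, 40 °C
Reagents that add atoms: none
Why: Olefin cross-metathesis between an allylically branched terminal alkene, slow to homodimerise, and an excess of an unhindered terminal alkene should be selective and predominantly E for steric reasons, with benzoquinone suppressing ruthenium hydride isomerisation of the benzylic allylic position.

Step 13
Reactants: 22 (2R,3E,6S)-1-iodo-2,8-bis[4-(tert-butyldimethylsilyloxy)phenyl]-6-(triethylsilyloxy)oct-3-ene; 12 (2S)-2-[4-(tert-butyldimethylsilyloxy)phenyl]-5-methoxy-4-oxo-7-(triisopropylsilyloxy)chromane-8-carbaldehyde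
Product: 25 (2S)-8-[(1S,3R,4E,7S)-3,9-bis[4-(tert-butyldimethylsilyloxy)phenyl]-1-hydroxy-7-(triethylsilyloxy)non-4-en-1-yl]-2-[4-(tert-butyldimethylsilyloxy)phenyl]-5-methoxy-7-(triisopropylsilyloxy)chroman-4-one, via alkyllithium 23 (not isolated), via alkyltitanium triisopropoxide 24 (not isolated)
Conditions: 22 (1.6 equiv), t-BuLi (3.3 equiv), Et2O/pentane, −78 °C; ClTi(OiPr)3 (1.7 equiv), −78 to −30 °C; then 12, (S)-3-(3,5-diphenylphenyl)-H8-BINOL (10 mol %), Ti(OiPr)4 (1.5 equiv), CH2Cl2, −20 to 0 °C; aq. Rochelle salt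
Reagents that add atoms: none
Why: Iodine–lithium exchange of the primary iodide with tert-butyllithium is polar and so avoids the primary radical that would undergo 1,2-vinyl or aryl shift, transmetalation gives a non-basic alkyltitanium that adds to the aldehyde and not to the C4 ketone, and the chiral titanium binaphtholate (titanium-catalysed enantioselective alkylation of aryl aldehydes; the (S)-ligand is taken to be the antipode that sends alkyl groups to the Si face) should set C1' as S, the remote C3' centre exerting little bias.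

Step 14
Reactants: 25 (2S)-8-[(1S,3R,4E,7S)-3,9-bis[4-(tert-butyldimethylsilyloxy)phenyl]-1-hydroxy-7-(triethylsilyloxy)non-4-en-1-yl]-2-[4-(tert-butyldimethylsilyloxy)phenyl]-5-methoxy-7-(triisopropylsilyloxy)chroman-4-one
Product: 26 (2S)-8-[(1S,3R,4E,7S)-1,7-dihydroxy-3,9-bis(4-hydroxyphenyl)non-4-en-1-yl]-7-hydroxy-2-(4-hydroxyphenyl)-5-methoxychroman-4-one
Conditions: TBAF/AcOH (1:1, 7 equiv), THF, 0 °C to rt; pH 7 work-up
Reagents that add atoms: none
Why: Fluoride-mediated desilylation buffered with acetic acid should cleave the four aryl silyl ethers and the triethylsilyl ether near neutrality, which avoids both base-induced ring opening and epimerisation at C2 and acid-induced ionisation of the C1' benzylic carbinol.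

**Compound list**

1 | 2,4-dihydroxy-6-methoxybenzaldehyde | COc1cc(O)cc(O)c1C=O | starting material
2 | 2,4-dihydroxy-3-iodo-6-methoxybenzaldehyde | COc1cc(O)c(I)c(O)c1C=O | intermediate
3 | 2-hydroxy-3-iodo-6-methoxy-4-(triisopropylsilyloxy)benzaldehyde | COc1cc(O[Si](C(C)C)(C(C)C)C(C)C)c(I)c(O)c1C=O | intermediate
4 | 4-acetoxystyrene | CC(=O)Oc1ccc(C=C)cc1 | starting material
5 | 4-vinylphenol | C=Cc1ccc(O)cc1 | intermediate
6 | 4-(tert-butyldimethylsilyloxy)styrene | C=Cc1ccc(O[Si](C)(C)C(C)(C)C)cc1 | intermediate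
7 | trimethyl orthoformate | COC(OC)OC | starting material
8 | 2-(dimethoxymethyl)-6-iodo-3-methoxy-5-(triisopropylsilyloxy)phenol | COc1cc(O[Si](C(C)C)(C(C)C)C(C)C)c(I)c(O)c1C(OC)OC | intermediate
9 | (6E)-2-iodo-5-methoxy-6-(methoxymethylidene)-3-(triisopropylsilyloxy)cyclohexa-2,4-dien-1-one | CO/C=C1\C(OC)=CC(O[Si](C(C)C)(C(C)C)C(C)C)=C(I)C1=O | intermediate
10 | (2S,4S)-2-[4-(tert-butyldimethylsilyloxy)phenyl]-8-iodo-4,5-dimethoxy-7-(triisopropylsilyloxy)chromane (2,4-cis 8-iodo-4-methoxyflavan) | COc1cc(O[Si](C(C)C)(C(C)C)C(C)C)c(I)c2c1[C@@H](OC)C[C@@H](c1ccc(O[Si](C)(C)C(C)(C)C)cc1)O2 | intermediate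
11 | (2S)-2-[4-(tert-butyldimethylsilyloxy)phenyl]-8-iodo-5-methoxy-7-(triisopropylsilyloxy)chroman-4-one | COc1cc(O[Si](C(C)C)(C(C)C)C(C)C)c(I)c2c1C(=O)C[C@@H](c1ccc(O[Si](C)(C)C(C)(C)C)cc1)O2 | intermediate
12 | (2S)-2-[4-(tert-butyldimethylsilyloxy)phenyl]-5-methoxy-4-oxo-7-(triisopropylsilyloxy)chromane-8-carbaldehyde | COc1cc(O[Si](C(C)C)(C(C)C)C(C)C)c(C=O)c2c1C(=O)C[C@@H](c1ccc(O[Si](C)(C)C(C)(C)C)cc1)O2 | intermediate
13 | tert-butyl(4-iodophenoxy)dimethylsilane | CC(C)(C)[Si](C)(C)Oc1ccc(I)cc1 | starting material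
14 | allyl alcohol | C=CCO | starting material
15 | 3-[4-(tert-butyldimethylsilyloxy)phenyl]propanal | O=CCCc1ccc(O[Si](C)(C)C(C)(C)C)cc1 | intermediate
16 | (3S)-1-[4-(tert-butyldimethylsilyloxy)phenyl]hex-5-en-3-ol | C=CC[C@@H](O)CCc1ccc(O[Si](C)(C)C(C)(C)C)cc1 | intermediate
17 | (3S)-1-[4-(tert-butyldimethylsilyloxy)phenyl]-3-(triethylsilyloxy)hex-5-ene | C=CC[C@@H](O[Si](CC)(CC)CC)CCc1ccc(O[Si](C)(C)C(C)(C)C)cc1 | intermediate
18 | (Z)-but-2-ene-1,4-diol | OC/C=C\CO | starting material
19 | 4-(tert-butyldimethylsilyloxy)phenylboronic acid | CC(C)(C)[Si](C)(C)Oc1ccc(B(O)O)cc1 | starting material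
20 | (2R)-2-[4-(tert-butyldimethylsilyloxy)phenyl]but-3-en-1-ol | OC[C@H](C=C)c1ccc(O[Si](C)(C)C(C)(C)C)cc1 | intermediate
21 | tert-butyl{4-[(2R)-1-iodobut-3-en-2-yl]phenoxy}dimethylsilane | IC[C@H](C=C)c1ccc(O[Si](C)(C)C(C)(C)C)cc1 | intermediate
22 | (2R,3E,6S)-1-iodo-2,8-bis[4-(tert-butyldimethylsilyloxy)phenyl]-6-(triethylsilyloxy)oct-3-ene | IC[C@H](/C=C/C[C@@H](O[Si](CC)(CC)CC)CCc1ccc(O[Si](C)(C)C(C)(C)C)cc1)c1ccc(O[Si](C)(C)C(C)(C)C)cc1 | intermediate
23 | alkyllithium from 22 (lithium in place of iodine) | [Li]C[C@H](/C=C/C[C@@H](O[Si](CC)(CC)CC)CCc1ccc(O[Si](C)(C)C(C)(C)C)cc1)c1ccc(O[Si](C)(C)C(C)(C)C)cc1 | intermediate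
24 | alkyltitanium triisopropoxide from 23 | CC(C)O[Ti](OC(C)C)(OC(C)C)C[C@H](/C=C/C[C@@H](O[Si](CC)(CC)CC)CCc1ccc(O[Si](C)(C)C(C)(C)C)cc1)c1ccc(O[Si](C)(C)C(C)(C)C)cc1 | intermediate
25 | (2S)-8-[(1S,3R,4E,7S)-3,9-bis[4-(tert-butyldimethylsilyloxy)phenyl]-1-hydroxy-7-(triethylsilyloxy)non-4-en-1-yl]-2-[4-(tert-butyldimethylsilyloxy)phenyl]-5-methoxy-7-(triisopropylsilyloxy)chroman-4-one | COc1cc(O[Si](C(C)C)(C(C)C)C(C)C)c([C@@H](O)C[C@H](/C=C/C[C@@H](O[Si](CC)(CC)CC)CCc2ccc(O[Si](C)(C)C(C)(C)C)cc2)c2ccc(O[Si](C)(C)C(C)(C)C)cc2)c2c1C(=O)C[C@@H](c1ccc(O[Si](C)(C)C(C)(C)C)cc1)O2 | intermediate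
26 | (2S)-8-[(1S,3R,4E,7S)-1,7-dihydroxy-3,9-bis(4-hydroxyphenyl)non-4-en-1-yl]-7-hydroxy-2-(4-hydroxyphenyl)-5-methoxychroman-4-one | COc1cc(O)c([C@@H](O)C[C@H](/C=C/C[C@@H](O)CCc2ccc(O)cc2)c2ccc(O)cc2)c2c1C(=O)C[C@@H](c1ccc(O)cc1)O2 | target

**Step count and risks**

Total: 14 steps. Longest linear sequence: 7 steps from 1 (steps 1, 2, 4, 5, 6, 13, 14); the chain branch from 13 runs through 6 steps (7, 8, 9, 12, 13, 14).

Steps most likely to fail:

1. Step 4 (proposed new method). The chiral acid may give low enantioselectivity at C2, or acid-induced oligomerisation of the styrene may outrun the cycloaddition. Fallback, setting out from 3, 6 and 7: the three components are combined under the established achiral-acid conditions (catalytic Sc(OTf)3 or camphorsulfonic acid, CH2Cl2, 0 °C), which give the 2,4-cis flavan as the racemate, that is 10 together with its mirror image, the (2R,4R)-flavan F1. Preparative chromatography on a chiral stationary phase removes F1, and enantiopure 10 re-enters the route before step 5.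

2. Step 13. Transfer of the bulky alkyl group to the doubly ortho-substituted, electron-rich aldehyde may be slow or poorly face-selective and waste the chain. Fallback, setting out from 21 and 12: 21 is converted by tert-butyllithium exchange (Et2O/pentane, −78 °C) into the small alkyllithium F2 and then, with ZnCl2 (0.5 equiv) and removal of LiCl, into the dialkylzinc F3. An excess of F3 with Ti(OiPr)4 and (1R,2R)-1,2-bis(trifluoromethanesulfonamido)cyclohexane (toluene, −20 °C) adds to 12 to give the truncated carbinol F4, whose C1' epimers are easier to separate. Cross-metathesis of F4 with 17 (second-generation Hoveyda–Grubbs catalyst, CH2Cl2, 40 °C) then gives 25, which re-enters before step 14.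

3. Step 6. Reduction of the hindered aryl–palladium intermediate before CO insertion would lead to hydrodeiodination. Fallback, setting out from 11: base-free Stille coupling with tributyl(vinyl)stannane (Pd(PPh3)4, CuI, toluene, 80 °C) gives the 8-vinylflavanone F5, and Lemieux–Johnson cleavage (OsO4 cat., NaIO4, 2,6-lutidine, dioxane/H2O) gives 12, which re-enters before step 13.

**Further compounds**

F1 | step 4 | (2R,4R)-2-[4-(tert-butyldimethylsilyloxy)phenyl]-8-iodo-4,5-dimethoxy-7-(triisopropylsilyloxy)chromane (enantiomer of 10) | COc1cc(O[Si](C(C)C)(C(C)C)C(C)C)c(I)c2c1[C@H](OC)C[C@H](c1ccc(O[Si](C)(C)C(C)(C)C)cc1)O2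
F2 | step 13 | {(2R)-2-[4-(tert-butyldimethylsilyloxy)phenyl]but-3-en-1-yl}lithium | [Li]C[C@H](C=C)c1ccc(O[Si](C)(C)C(C)(C)C)cc1
F3 | step 13 | bis{(2R)-2-[4-(tert-butyldimethylsilyloxy)phenyl]but-3-en-1-yl}zinc | [Zn](C[C@H](C=C)c1ccc(O[Si](C)(C)C(C)(C)C)cc1)C[C@H](C=C)c1ccc(O[Si](C)(C)C(C)(C)C)cc1
F4 | step 13 | (2S)-2-[4-(tert-butyldimethylsilyloxy)phenyl]-8-{(1S,3R)-3-[4-(tert-butyldimethylsilyloxy)phenyl]-1-hydroxypent-4-en-1-yl}-5-methoxy-7-(triisopropylsilyloxy)chroman-4-one | COc1cc(O[Si](C(C)C)(C(C)C)C(C)C)c([C@@H](O)C[C@H](C=C)c2ccc(O[Si](C)(C)C(C)(C)C)cc2)c2c1C(=O)C[C@@H](c1ccc(O[Si](C)(C)C(C)(C)C)cc1)O2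
F5 | step 6 | (2S)-2-[4-(tert-butyldimethylsilyloxy)phenyl]-8-ethenyl-5-methoxy-7-(triisopropylsilyloxy)chroman-4-one | COc1cc(O[Si](C(C)C)(C(C)C)C(C)C)c(C=C)c2c1C(=O)C[C@@H](c1ccc(O[Si](C)(C)C(C)(C)C)cc1)O2
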